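## Retrosynthetic overview

1. Target 53 ⇐ global desilylation of nona-TBS macrolactone 52 ⇐ one-pot ring-closing metathesis/hydrogenation of acyclic diene ester 50 at C11–C12; this is the only ring-forming event (the 36-membered lactone).
2. Enabling feature: C11–C12 is the central bond of the anti-1,5-diol C9/C13 and sits across the 36-membered ring (C1–C35 plus ring O) from the ester. C9 is made as a homoallylic and C13 as an allylic carbinol, and the ring holds no other C=C, so both alkene handles arrive with the stereocentres and the new alkene is erased by hydrogenation.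
3. 50 ⇐ Evans–Tishchenko union of C1 aldehyde 11 with the C33-keto/C35-hydroxy chain 48 (C1–O–C35 ester and C33 in one step); 48 ⇐ C33 dithiane 45 + C34–C40 epoxide 16 (Sharpless epoxidation, AlMe3 opening).
4. C12–C33 chain ⇐ silyl-dithiane (C27) linchpin joining epoxide 21 (C28–C33) to C2-symmetric bis-epoxide 32 (C12–C26); the second epoxide of 32 becomes the C13 vinyl carbinol; C27 by 1,3-syn reduction.
5. 32 ⇐ double Noyori hydrogenation (C17, C21) and (S)-epichlorohydrin (C13, C25; also C29 in 21); 11 ⇐ methyl (R)-3-methylglutarate by two allylboration/hydroformylation cycles (C5, C9).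

Key step: step 33

Remark: locants C1–C40 are those of the target (C1 = lactone carbonyl, ring O on C35, C36 = methyl-bearing CH, C37–C40 = butyl); terminal =CH2 carbons later lost as ethylene carry no locant. (+)-Ipc2B(allyl) is the reagent derived from (−)-α-pinene, and bromide 17 is assumed to be purchasable. TBS = tert-butyldimethylsilyl, PMB = 4-methoxybenzyl.

## Route

### Part A – C1–C11 aldehyde 11

Step 1
Reactants: 1 methyl hydrogen (R)-3-methylglutarate
Product: 2 methyl (3R)-5-hydroxy-3-methylpentanoate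
Conditions: BH3·SMe2, THF, −10 °C → rt; then MeOH
Reagents that add atoms: none
Why: Chemoselective borane reduction: the free acid is reduced via its acyloxyborane much faster than the methyl ester, so the future C5 terminus is differentiated from C1 without touching C3.

Step 2
Reactants: 2 methyl (3R)-5-hydroxy-3-methylpentanoate
Product: 3 methyl (3R)-3-methyl-5-oxopentanoate
Conditions: Dess–Martin periodinane, CH2Cl2, 0 °C → rt
Reagents that add atoms: none
Why: Dess–Martin oxidation should stop cleanly at the aldehyde under non-epimerising conditions and leave the ester untouched.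

Step 3
Reactants: 3 methyl (3R)-3-methyl-5-oxopentanoate
Product: 5 methyl (3R,5R)-5-hydroxy-3-methyloct-7-enoate, via borinate 4 (not isolated)
Conditions: (+)-Ipc2B(allyl), Et2O, −78 °C; then HOCH2CH2NH2, rt
Reagents that add atoms: (+)-B-allyldiisopinocampheylborane, C=CCB([C@H]1C[C@H]2C[C@@H]([C@@H]1C)C2(C)C)[C@H]1C[C@H]2C[C@@H]([C@@H]1C)C2(C)C
Why: Brown allylboration through a chair Zimmerman–Traxler transition state should set C5 (R) under reagent control (the remote C3 methyl has little influence), and the neutral ethanolamine work-up avoids δ-lactonisation.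

Step 4
Reactants: 5 methyl (3R,5R)-5-hydroxy-3-methyloct-7-enoate
Product: 6 methyl (3R,5R)-5-(TBS-oxy)-3-methyloct-7-enoate
Conditions: TBSOTf, 2,6-lutidine, CH2Cl2, −78 °C
Reagents that add atoms: tert-butyldimethylsilyl triflate, CC(C)(C)[Si](C)(C)OS(=O)(=O)C(F)(F)F
Why: Silylation of the crude δ-hydroxy ester caps the C5 oxygen before it can lactonise onto C1.

Step 5
Reactants: 6 methyl (3R,5R)-5-(TBS-oxy)-3-methyloct-7-enoate
Product: 7 methyl (3R,5R)-5-(TBS-oxy)-3-methyl-9-oxononanoate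
Conditions: Rh(CO)2(acac) (1 mol%), BIPHEPHOS (2 mol%), CO/H2 (1:1, 5 bar), toluene, 60 °C
Reagents that add atoms: carbon monoxide, [C-]#[O+]
Why: Linear-selective Rh/bisphosphite hydroformylation of the terminal alkene should deliver the C9 aldehyde, installing the three-methylene spacer of the 1,5-diol with ester and silyl ether intact.

Step 6
Reactants: 7 methyl (3R,5R)-5-(TBS-oxy)-3-methyl-9-oxononanoate
Product: 9 methyl (3R,5R,9S)-5-(TBS-oxy)-9-hydroxy-3-methyldodec-11-enoate, via borinate 8 (not isolated)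
Conditions: (+)-Ipc2B(allyl), Et2O, −78 °C; then HOCH2CH2NH2, rt
Reagents that add atoms: (+)-B-allyldiisopinocampheylborane, C=CCB([C@H]1C[C@H]2C[C@@H]([C@@H]1C)C2(C)C)[C@H]1C[C@H]2C[C@@H]([C@@H]1C)C2(C)C
Why: A second reagent-controlled Brown allylboration should set C9 (9S here, 9R in the target after the priority change) syn to C5 and install the allyl group whose internal carbon is C11.

Step 7
Reactants: 9 methyl (3R,5R,9S)-5-(TBS-oxy)-9-hydroxy-3-methyldodec-11-enoate
Product: 10 methyl (3R,5R,9S)-5,9-bis(TBS-oxy)-3-methyldodec-11-enoate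
Conditions: TBSOTf, 2,6-lutidine, CH2Cl2, −78 °C
Reagents that add atoms: tert-butyldimethylsilyl triflate, CC(C)(C)[Si](C)(C)OS(=O)(=O)C(F)(F)F
Why: Standard silyl protection of the secondary homoallylic alcohol.

Step 8
Reactants: 10 methyl (3R,5R,9S)-5,9-bis(TBS-oxy)-3-methyldodec-11-enoate
Product: 11 (3R,5R,9S)-5,9-bis(TBS-oxy)-3-methyldodec-11-enal
Conditions: DIBAL-H (1.1 equiv), CH2Cl2, −78 °C
Reagents that add atoms: none
Why: Partial ester reduction: the tetrahedral aluminium hemiacetal is stable at −78 °C and should collapse to the C1 aldehyde only on work-up.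

### Part B – C34–C40 epoxide 16

Step 9
Reactants: 12 (E)-hept-2-en-1-ol
Product: 13 [(2R,3R)-3-butyloxiran-2-yl]methanol
Conditions: Ti(OiPr)4 (5 mol%), D-(−)-diisopropyl tartrate (6 mol%), t-BuOOH, 4 Å MS, CH2Cl2, −20 °C
Reagents that add atoms: tert-butyl hydroperoxide, CC(C)(C)OO
Why: Sharpless asymmetric epoxidation with the D-tartrate should give the (2R,3R)-epoxide, fixing the absolute configuration of the future C35 and C36.

Step 10
Reactants: 13 [(2R,3R)-3-butyloxiran-2-yl]methanol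
Product: 14 (2S,3S)-3-methylheptane-1,2-diol
Conditions: AlMe3 (3 equiv), hexane/CH2Cl2, 0 °C → rt
Reagents that add atoms: trimethylaluminium, C[Al](C)C
Why: Trimethylaluminium opens 2,3-epoxy alcohols at C3 with inversion (aluminium alkoxide-directed SN2), giving the anti methyl/hydroxyl pair and so setting C36 (S) while C35 keeps its oxygen.

Step 11
Reactants: 14 (2S,3S)-3-methylheptane-1,2-diol
Product: 16 (2S)-2-[(2S)-hexan-2-yl]oxirane, via monotosylate 15 (not isolated)
Conditions: NaH (2.5 equiv), 1-(p-toluenesulfonyl)imidazole, THF, 0 °C → rt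
Reagents that add atoms: none
Why: Selective sulfonylation of the primary alkoxide and intramolecular Williamson (3-exo-tet) closure by the secondary alkoxide should give the terminal epoxide with retention at C35.

### Part C – C28–C33 epoxide 21

Step 12
Reactants: 17 1-[(3-bromopropoxy)methyl]-4-methoxybenzene; 18 (S)-epichlorohydrin
Product: 20 (2S)-1-chloro-6-[(4-methoxybenzyl)oxy]hexan-2-ol, via Grignard reagent 19 (not isolated)
Conditions: Mg, THF, rt; then CuI (10 mol%), 18, −40 °C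
Reagents that add atoms: none
Why: Copper-catalysed Grignard opening of epichlorohydrin at the unsubstituted epoxide carbon is an SN2 process that leaves the stereocentre (future C29) untouched.

Step 13
Reactants: 20 (2S)-1-chloro-6-[(4-methoxybenzyl)oxy]hexan-2-ol
Product: 21 (2S)-2-{4-[(4-methoxybenzyl)oxy]butyl}oxirane
Conditions: NaOH, H2O/Et2O, rt
Reagents that add atoms: none
Why: Base-induced 3-exo-tet closure of the chlorohydrin gives the terminal epoxide without touching the stereocentre.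

### Part D – C12–C26 bis-epoxide 32

Step 14
Reactants: 22 glutaryl dichloride; 23 Meldrum's acid
Product: 25 dimethyl 3,7-dioxononanedioate, via acyl Meldrum adduct 24 (not isolated)
Conditions: pyridine, CH2Cl2, 0 °C → rt; then MeOH, reflux
Reagents that add atoms: methanol, CO
Why: C-acylation of Meldrum's acid followed by methanolysis with loss of acetone and CO2 (acyl ketene pathway) is the standard route to β-keto esters and should work twice on the diacid chloride.

Step 15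
Reactants: 25 dimethyl 3,7-dioxononanedioate
Product: 26 dimethyl (3R,7R)-3,7-dihydroxynonanedioate
Conditions: H2 (50 bar), RuCl2[(R)-BINAP] (0.2 mol%), MeOH, 50 °C
Reagents that add atoms: none
Why: Noyori asymmetric hydrogenation of β-keto esters with (R)-BINAP–Ru gives (R)-β-hydroxy esters, so two independent catalyst-controlled reductions should set C17 and C21 with the meso isomer statistically suppressed.

Step 16
Reactants: 26 dimethyl (3R,7R)-3,7-dihydroxynonanedioate
Product: 27 dimethyl (3R,7R)-3,7-bis(TBS-oxy)nonanedioate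
Conditions: TBSCl, imidazole, DMF, rt
Reagents that add atoms: tert-butyldimethylsilyl chloride, CC(C)(C)[Si](C)(C)Cl
Why: Standard silylation of β-hydroxy esters.

Step 17
Reactants: 27 dimethyl (3R,7R)-3,7-bis(TBS-oxy)nonanedioate
Product: 28 (3R,7R)-3,7-bis(TBS-oxy)nonane-1,9-diol
Conditions: LiBH4, THF, 0 °C → rt
Reagents that add atoms: none
Why: Lithium borohydride reduces both esters to primary alcohols without disturbing the silyl ethers.

Step 18
Reactants: 28 (3R,7R)-3,7-bis(TBS-oxy)nonane-1,9-diol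
Product: 29 (3R,7R)-1,9-dibromo-3,7-bis(TBS-oxy)nonane
Conditions: CBr4, PPh3, CH2Cl2, 0 °C
Reagents that add atoms: carbon tetrabromide, BrC(Br)(Br)Br
Why: Appel bromination converts both primary alcohols into bromides under neutral conditions.

Step 19
Reactants: 29 (3R,7R)-1,9-dibromo-3,7-bis(TBS-oxy)nonane; 18 (S)-epichlorohydrin
Product: 31 (2S,6S,10S,14S)-1,15-dichloro-6,10-bis(TBS-oxy)pentadecane-2,14-diol, via bis-Grignard reagent 30 (not isolated)
Conditions: Mg, THF, 40 °C; then CuI (20 mol%), 18 (2.4 equiv), −40 °C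
Reagents that add atoms: none
Why: Double copper-catalysed Grignard opening of (S)-epichlorohydrin at its CH2 terminus brings in C13 and C25 from the chiral pool and keeps the C2 symmetry.

Step 20
Reactants: 31 (2S,6S,10S,14S)-1,15-dichloro-6,10-bis(TBS-oxy)pentadecane-2,14-diol
Product: 32 (2S,2'S)-2,2'-[(4S,8S)-4,8-bis(TBS-oxy)undecane-1,11-diyl]bis(oxirane)
Conditions: NaOH, H2O/Et2O, rt
Reagents that add atoms: none
Why: Twofold 3-exo-tet chlorohydrin closure gives the C2-symmetric bis-epoxide whose two ends are homotopic.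

### Part E – assembly and endgame

Step 21
Reactants: 33 2-(tert-butyldimethylsilyl)-1,3-dithiane; 21 (2S)-2-{4-[(4-methoxybenzyl)oxy]butyl}oxirane; 32 (2S,2'S)-2,2'-[(4S,8S)-4,8-bis(TBS-oxy)undecane-1,11-diyl]bis(oxirane)
Product: 37 C12–C33 epoxy alcohol (C27 1,3-dithiane; 29-OTBS; 25-OH; 17,21-bis-OTBS; 12,13-epoxide; 33-OPMB; 13S,17S,21S,25S,29S), via lithiodithiane 34 (not isolated), via lithium alkoxide 35 (not isolated), via dithiane carbanion 36 (not isolated)
Conditions: t-BuLi, Et2O, −78 → −45 °C; 21, −78 → −25 °C; then 32 (3 equiv), HMPA/THF, −78 → −40 °C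
Reagents that add atoms: none
Why: Three-component silyl-dithiane linchpin coupling: the lithiated dithiane opens 21 at C28, HMPA triggers the 1,4-Brook rearrangement that silylates the C29 oxygen and regenerates the carbanion at C27, and this opens one of the two homotopic epoxides of excess 32 at C26, so no new stereocentre is formed and mono-opening is controlled by stoichiometry.

Step 22
Reactants: 37 C12–C33 epoxy alcohol
Product: 38 C12–C33 allylic alcohol (C13 vinyl carbinol; 13,25-diol; C27 dithiane; 17,21,29-tris-OTBS; 33-OPMB; 13S,17S,21S,25S,29S)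
Conditions: Me3S+ I− (5 equiv), n-BuLi (4.8 equiv), THF, −10 °C → rt
Reagents that add atoms: trimethylsulfonium iodide, C[S+](C)C.[I-]
Why: Dimethylsulfonium methylide opens the terminal epoxide at C12 and the γ-oxido sulfonium salt eliminates dimethyl sulfide, a one-carbon homologation that turns the spare epoxide into the C13 vinyl carbinol with retention at C13.

Step 23
Reactants: 38 C12–C33 allylic alcohol
Product: 39 C12–C33 β-hydroxy ketone (27-oxo; 13,25-diol; 13S,17S,21S,25S,29S)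
Conditions: MeI, CaCO3, MeCN/H2O (9:1), 45 °C
Reagents that add atoms: water, O
Why: S-methylation and buffered hydrolysis unmask the C27 ketone under conditions that should spare the silyl ethers, the PMB ether and the alkene.

Step 24
Reactants: 39 C12–C33 β-hydroxy ketone
Product: 41 C12–C33 triol (13,25,27-triol; 13S,17S,21S,25S,27S,29S), via boron chelate 40 (not isolated)
Conditions: Et2BOMe, THF/MeOH (4:1), −78 °C; NaBH4; then MeOH co-evaporation
Reagents that add atoms: none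
Why: Narasaka–Prasad reduction: the six-membered diethylboron chelate of the C25 hydroxyl and C27 ketone takes axial hydride from outside, which should give the 25,27-syn diol and so set C27.

Step 25
Reactants: 41 C12–C33 triol
Product: 42 C12–C33 hexakis-TBS ether (OTBS at C13, C17, C21, C25, C27, C29; 33-OPMB; 13S,17R,21R,25S,27R,29S)
Conditions: TBSOTf, 2,6-lutidine, CH2Cl2, −78 → 0 °C
Reagents that add atoms: tert-butyldimethylsilyl triflate, CC(C)(C)[Si](C)(C)OS(=O)(=O)C(F)(F)F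
Why: Exhaustive silylation of the three secondary alcohols gives one uniform protecting group for the final deprotection.

Step 26
Reactants: 42 C12–C33 hexakis-TBS ether
Product: 43 C12–C33 primary alcohol (33-OH; 13S,17R,21R,25S,27R,29S)
Conditions: DDQ, CH2Cl2/pH 7 buffer (10:1), 0 °C
Reagents that add atoms: none
Why: Oxidative PMB cleavage by DDQ proceeds through the benzylic oxocarbenium ion and should not affect silyl ethers or the terminal alkene.

Step 27
Reactants: 43 C12–C33 primary alcohol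
Product: 44 C12–C33 aldehyde (33-al; 13S,17R,21R,25S,27S,29S)
Conditions: Dess–Martin periodinane, CH2Cl2, rt
Reagents that add atoms: none
Why: Dess–Martin oxidation of the primary alcohol to the C33 aldehyde.

Step 28
Reactants: 44 C12–C33 aldehyde
Product: 45 C33 1,3-dithiane of the C12–C33 chain (13S,17R,21R,25S,27S,29S)
Conditions: HS(CH2)3SH, BF3·OEt2, CH2Cl2, −78 → −40 °C
Reagents that add atoms: propane-1,3-dithiol, SCCCS
Why: Lewis-acid-catalysed dithioacetalisation at low temperature turns C33 into an acyl-anion equivalent while the secondary silyl ethers should survive.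

Step 29
Reactants: 45 C33 1,3-dithiane of the C12–C33 chain; 16 (2S)-2-[(2S)-hexan-2-yl]oxirane
Product: 47 C12–C40 β-hydroxy dithiane (35-OH; C33 dithiane; 13S,17R,21R,25S,27S,29S,35R,36S), via lithiodithiane 46 (not isolated)
Conditions: t-BuLi, THF/HMPA (10:1), −78 °C; then 16 (2 equiv), −78 → −20 °C
Reagents that add atoms: none
Why: Corey–Seebach umpolung: the 2-lithio-1,3-dithiane attacks the unsubstituted carbon (C34) of the epoxide, so C35 and C36 are carried over unchanged from 16.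

Step 30
Reactants: 47 C12–C40 β-hydroxy dithiane
Product: 48 C12–C40 β-hydroxy ketone (33-oxo; 35-OH; 13S,17R,21R,25S,27S,29S,35R,36S)
Conditions: MeI, CaCO3, MeCN/H2O (9:1), 45 °C
Reagents that add atoms: water, O
Why: Mild alkylative dithiane hydrolysis reveals the C33 ketone β to the C35 hydroxyl without retro-aldol or elimination.

Step 31
Reactants: 48 C12–C40 β-hydroxy ketone; 11 (3R,5R,9S)-5,9-bis(TBS-oxy)-3-methyldodec-11-enal
Product: 49 seco diene ester with free 33-OH (C1–O–C35 ester; 3R,5R,9S,13S,17R,21R,25S,27R,29S,33S,35R,36S)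
Conditions: 11 (2.5 equiv), SmI2 (30 mol%), THF, −10 °C
Reagents that add atoms: none
Why: Evans–Tishchenko reaction: the samarium-bound hemiacetal formed from the C35 hydroxyl and aldehyde 11 delivers hydride intramolecularly to the C33 ketone through a chair-like six-membered transition state, which should give the 33,35-anti relationship and place the C1 acyl group on the hindered C35 oxygen in the same operation.

Step 32
Reactants: 49 seco diene ester with free 33-OH
Product: 50 nona-TBS diene ester (3R,5R,9S,13S,17R,21R,25S,27S,29S,33S,35R,36S)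
Conditions: TBSOTf, 2,6-lutidine, CH2Cl2, −78 °C
Reagents that add atoms: tert-butyldimethylsilyl triflate, CC(C)(C)[Si](C)(C)OS(=O)(=O)C(F)(F)F
Why: Immediate low-temperature silylation of the C33 hydroxyl blocks 1,3-acyl migration from the C35 oxygen.

Step 33
Reactants: 50 nona-TBS diene ester
Product: 52 nona-TBS macrolactone (3R,5R,9R,13S,17S,21R,25S,27S,29S,33S,35R,36S), via cycloalkene 51 (not isolated)
Conditions: Grubbs second-generation catalyst (10 mol%), ClCH2CH2Cl (0.5 mM), 60 °C, Ar sparge; then H2 (7 bar), 70 °C, same pot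
Reagents that add atoms: none
Why: Ring-closing olefin metathesis: the ruthenium alkylidene initiates at the unhindered C10–C11 allyl terminus and undergoes [2+2] cycloaddition/cycloreversion with the C12 vinyl group of the C13 allylic silyl ether, releasing ethylene and closing C11=C12, after which hydrogen converts the ruthenium residue into a hydride that saturates this alkene in the same pot. The closest known reaction type is macrocyclic ring-closing metathesis of ester-tethered α,ω-dienes followed by tandem ruthenium-catalysed hydrogenation. The single ring, the 36-membered lactone (C1–C35 plus O), is closed end-to-end as a macrocyclisation at the site most remote from the ester, with no small-ring or transannular constraint. No stereocentre is created: alkene geometry is erased by the hydrogenation and all twelve stereocentres are already in place, C9 and C13 having been introduced together with their alkene handles. The step needs ring closure to outrun intermolecular metathesis, which high dilution, ethylene removal and the low homodimerisation tendency of the hindered C13 vinyl group should secure; chemoselectivity is not an issue because 50 has no other C=C and the ester and silyl ethers are inert to the catalyst and to hydrogen.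

Step 34
Reactants: 52 nona-TBS macrolactone
Product: 53 CNP0225459.2 (target)
Conditions: HF·pyridine, pyridine, THF, 0 °C → rt
Reagents that add atoms: none
Why: Buffered acidic fluoride should remove all nine silyl ethers while avoiding the base-mediated translactonisation that a free polyol lactone would risk.

## Compound list

1 | methyl hydrogen (R)-3-methylglutarate | COC(=O)C[C@H](C)CC(=O)O | starting material
2 | methyl (3R)-5-hydroxy-3-methylpentanoate | COC(=O)C[C@H](C)CCO | intermediate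
3 | methyl (3R)-3-methyl-5-oxopentanoate | COC(=O)C[C@H](C)CC=O | intermediate
4 | diisopinocampheylborinate of 5 | COC(=O)C[C@H](C)C[C@H](OB([C@H]1C[C@H]2C[C@@H]([C@@H]1C)C2(C)C)[C@H]1C[C@H]2C[C@@H]([C@@H]1C)C2(C)C)CC=C | intermediate
5 | methyl (3R,5R)-5-hydroxy-3-methyloct-7-enoate | COC(=O)C[C@H](C)C[C@H](O)CC=C | intermediate
6 | methyl (3R,5R)-5-(TBS-oxy)-3-methyloct-7-enoate | COC(=O)C[C@H](C)C[C@H](O[Si](C)(C)C(C)(C)C)CC=C | intermediate
7 | methyl (3R,5R)-5-(TBS-oxy)-3-methyl-9-oxononanoate | COC(=O)C[C@H](C)C[C@H](O[Si](C)(C)C(C)(C)C)CCCC=O | intermediate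
8 | diisopinocampheylborinate of 9 | COC(=O)C[C@H](C)C[C@H](O[Si](C)(C)C(C)(C)C)CCC[C@H](OB([C@H]1C[C@H]2C[C@@H]([C@@H]1C)C2(C)C)[C@H]1C[C@H]2C[C@@H]([C@@H]1C)C2(C)C)CC=C | intermediate
9 | methyl (3R,5R,9S)-5-(TBS-oxy)-9-hydroxy-3-methyldodec-11-enoate | COC(=O)C[C@H](C)C[C@H](O[Si](C)(C)C(C)(C)C)CCC[C@H](O)CC=C | intermediate
10 | methyl (3R,5R,9S)-5,9-bis(TBS-oxy)-3-methyldodec-11-enoate | COC(=O)C[C@H](C)C[C@H](O[Si](C)(C)C(C)(C)C)CCC[C@H](O[Si](C)(C)C(C)(C)C)CC=C | intermediate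
11 | (3R,5R,9S)-5,9-bis(TBS-oxy)-3-methyldodec-11-enal | O=CC[C@H](C)C[C@H](O[Si](C)(C)C(C)(C)C)CCC[C@H](O[Si](C)(C)C(C)(C)C)CC=C | intermediate
12 | (E)-hept-2-en-1-ol | CCCC/C=C/CO | starting material
13 | [(2R,3R)-3-butyloxiran-2-yl]methanol | CCCC[C@H]1O[C@@H]1CO | intermediate
14 | (2S,3S)-3-methylheptane-1,2-diol | CCCC[C@H](C)[C@H](O)CO | intermediate
15 | (2S,3S)-2-hydroxy-3-methylheptyl p-toluenesulfonate | CCCC[C@H](C)[C@H](O)COS(=O)(=O)c1ccc(C)cc1 | intermediate
16 | (2S)-2-[(2S)-hexan-2-yl]oxirane | CCCC[C@H](C)[C@H]1CO1 | intermediate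
17 | 1-[(3-bromopropoxy)methyl]-4-methoxybenzene | COc1ccc(COCCCBr)cc1 | starting material
18 | (S)-epichlorohydrin | ClC[C@@H]1CO1 | starting material
19 | {3-[(4-methoxybenzyl)oxy]propyl}magnesium bromide | COc1ccc(COCCC[Mg]Br)cc1 | intermediate
20 | (2S)-1-chloro-6-[(4-methoxybenzyl)oxy]hexan-2-ol | COc1ccc(COCCCC[C@H](O)CCl)cc1 | intermediate
21 | (2S)-2-{4-[(4-methoxybenzyl)oxy]butyl}oxirane | COc1ccc(COCCCC[C@H]2CO2)cc1 | intermediate
22 | glutaryl dichloride | O=C(Cl)CCCC(=O)Cl | starting material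
23 | Meldrum's acid | CC1(C)OC(=O)CC(=O)O1 | starting material
24 | 5,5'-glutaryl-bis(2,2-dimethyl-1,3-dioxane-4,6-dione) | CC1(C)OC(=O)C(C(=O)CCCC(=O)C2C(=O)OC(C)(C)OC2=O)C(=O)O1 | intermediate
25 | dimethyl 3,7-dioxononanedioate | COC(=O)CC(=O)CCCC(=O)CC(=O)OC | intermediate
26 | dimethyl (3R,7R)-3,7-dihydroxynonanedioate | COC(=O)C[C@H](O)CCC[C@@H](O)CC(=O)OC | intermediate
27 | dimethyl (3R,7R)-3,7-bis(TBS-oxy)nonanedioate | COC(=O)C[C@H](O[Si](C)(C)C(C)(C)C)CCC[C@@H](O[Si](C)(C)C(C)(C)C)CC(=O)OC | intermediate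
28 | (3R,7R)-3,7-bis(TBS-oxy)nonane-1,9-diol | OCC[C@H](O[Si](C)(C)C(C)(C)C)CCC[C@@H](O[Si](C)(C)C(C)(C)C)CCO | intermediate
29 | (3R,7R)-1,9-dibromo-3,7-bis(TBS-oxy)nonane | BrCC[C@H](O[Si](C)(C)C(C)(C)C)CCC[C@@H](O[Si](C)(C)C(C)(C)C)CCBr | intermediate
30 | bis-Grignard reagent of 29 | Br[Mg]CC[C@H](O[Si](C)(C)C(C)(C)C)CCC[C@@H](O[Si](C)(C)C(C)(C)C)CC[Mg]Br | intermediate
31 | (2S,6S,10S,14S)-1,15-dichloro-6,10-bis(TBS-oxy)pentadecane-2,14-diol | ClC[C@@H](O)CCC[C@H](O[Si](C)(C)C(C)(C)C)CCC[C@@H](O[Si](C)(C)C(C)(C)C)CCC[C@H](O)CCl | intermediate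
32 | (2S,2'S)-2,2'-[(4S,8S)-4,8-bis(TBS-oxy)undecane-1,11-diyl]bis(oxirane) | C1O[C@H]1CCC[C@H](O[Si](C)(C)C(C)(C)C)CCC[C@@H](O[Si](C)(C)C(C)(C)C)CCC[C@H]1CO1 | intermediate
33 | 2-(tert-butyldimethylsilyl)-1,3-dithiane | CC(C)(C)[Si](C)(C)C1SCCCS1 | starting material
34 | 2-lithio-2-(tert-butyldimethylsilyl)-1,3-dithiane | [Li]C1([Si](C)(C)C(C)(C)C)SCCCS1 | intermediate
35 | lithium alkoxide from 34 and 21 (C29–OLi; C27 silyl dithiane) | COc1ccc(COCCCC[C@H](O[Li])CC2([Si](C)(C)C(C)(C)C)SCCCS2)cc1 | intermediate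
36 | Brook-rearranged C27 lithiodithiane (C29–OTBS) | COc1ccc(COCCCC[C@H](O[Si](C)(C)C(C)(C)C)CC2([Li])SCCCS2)cc1 | intermediate
37 | C12–C33 epoxy alcohol (C27 dithiane; 29-OTBS; 25-OH; 17,21-bis-OTBS; 12,13-epoxide; 33-OPMB; 13S,17S,21S,25S,29S) | COc1ccc(COCCCC[C@H](O[Si](C)(C)C(C)(C)C)CC2(SCCCS2)C[C@@H](O)CCC[C@H](O[Si](C)(C)C(C)(C)C)CCC[C@@H](O[Si](C)(C)C(C)(C)C)CCC[C@H]2CO2)cc1 | intermediate
38 | C12–C33 allylic alcohol (C13 vinyl carbinol; 13,25-diol; C27 dithiane; 13S,17S,21S,25S,29S) | COc1ccc(COCCCC[C@H](O[Si](C)(C)C(C)(C)C)CC2(SCCCS2)C[C@@H](O)CCC[C@H](O[Si](C)(C)C(C)(C)C)CCC[C@@H](O[Si](C)(C)C(C)(C)C)CCC[C@H](O)C=C)cc1 | intermediate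
39 | C12–C33 β-hydroxy ketone (27-oxo; 13,25-diol; 13S,17S,21S,25S,29S) | COc1ccc(COCCCC[C@H](O[Si](C)(C)C(C)(C)C)CC(=O)C[C@@H](O)CCC[C@H](O[Si](C)(C)C(C)(C)C)CCC[C@@H](O[Si](C)(C)C(C)(C)C)CCC[C@H](O)C=C)cc1 | intermediate
40 | C25-O-diethylboryl chelate of 39 | COc1ccc(COCCCC[C@H](O[Si](C)(C)C(C)(C)C)CC(=O)C[C@@H](OB(CC)CC)CCC[C@H](O[Si](C)(C)C(C)(C)C)CCC[C@@H](O[Si](C)(C)C(C)(C)C)CCC[C@H](O)C=C)cc1 | intermediate
41 | C12–C33 triol (13,25,27-triol; 13S,17S,21S,25S,27S,29S) | COc1ccc(COCCCC[C@H](O[Si](C)(C)C(C)(C)C)C[C@@H](O)C[C@@H](O)CCC[C@H](O[Si](C)(C)C(C)(C)C)CCC[C@@H](O[Si](C)(C)C(C)(C)C)CCC[C@H](O)C=C)cc1 | intermediate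
42 | C12–C33 hexakis-TBS ether (33-OPMB; 13S,17R,21R,25S,27R,29S) | COc1ccc(COCCCC[C@H](O[Si](C)(C)C(C)(C)C)C[C@@H](O[Si](C)(C)C(C)(C)C)C[C@@H](O[Si](C)(C)C(C)(C)C)CCC[C@H](O[Si](C)(C)C(C)(C)C)CCC[C@@H](O[Si](C)(C)C(C)(C)C)CCC[C@H](O[Si](C)(C)C(C)(C)C)C=C)cc1 | intermediate
43 | C12–C33 primary alcohol (33-OH; 13S,17R,21R,25S,27R,29S) | OCCCC[C@H](O[Si](C)(C)C(C)(C)C)C[C@@H](O[Si](C)(C)C(C)(C)C)C[C@@H](O[Si](C)(C)C(C)(C)C)CCC[C@H](O[Si](C)(C)C(C)(C)C)CCC[C@@H](O[Si](C)(C)C(C)(C)C)CCC[C@H](O[Si](C)(C)C(C)(C)C)C=C | intermediate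
44 | C12–C33 aldehyde (33-al; 13S,17R,21R,25S,27S,29S) | O=CCCC[C@H](O[Si](C)(C)C(C)(C)C)C[C@@H](O[Si](C)(C)C(C)(C)C)C[C@@H](O[Si](C)(C)C(C)(C)C)CCC[C@H](O[Si](C)(C)C(C)(C)C)CCC[C@@H](O[Si](C)(C)C(C)(C)C)CCC[C@H](O[Si](C)(C)C(C)(C)C)C=C | intermediate
45 | C33 1,3-dithiane of the C12–C33 chain (13S,17R,21R,25S,27S,29S) | S1CCCSC1CCC[C@H](O[Si](C)(C)C(C)(C)C)C[C@@H](O[Si](C)(C)C(C)(C)C)C[C@@H](O[Si](C)(C)C(C)(C)C)CCC[C@H](O[Si](C)(C)C(C)(C)C)CCC[C@@H](O[Si](C)(C)C(C)(C)C)CCC[C@H](O[Si](C)(C)C(C)(C)C)C=C | intermediate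
46 | C33 lithiodithiane from 45 | [Li]C1(SCCCS1)CCC[C@H](O[Si](C)(C)C(C)(C)C)C[C@@H](O[Si](C)(C)C(C)(C)C)C[C@@H](O[Si](C)(C)C(C)(C)C)CCC[C@H](O[Si](C)(C)C(C)(C)C)CCC[C@@H](O[Si](C)(C)C(C)(C)C)CCC[C@H](O[Si](C)(C)C(C)(C)C)C=C | intermediate
47 | C12–C40 β-hydroxy dithiane (35-OH; C33 dithiane; 13S,17R,21R,25S,27S,29S,35R,36S) | CCCC[C@H](C)[C@H](O)CC1(SCCCS1)CCC[C@H](O[Si](C)(C)C(C)(C)C)C[C@@H](O[Si](C)(C)C(C)(C)C)C[C@@H](O[Si](C)(C)C(C)(C)C)CCC[C@H](O[Si](C)(C)C(C)(C)C)CCC[C@@H](O[Si](C)(C)C(C)(C)C)CCC[C@H](O[Si](C)(C)C(C)(C)C)C=C | intermediate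
48 | C12–C40 β-hydroxy ketone (33-oxo; 35-OH; 13S,17R,21R,25S,27S,29S,35R,36S) | CCCC[C@H](C)[C@H](O)CC(=O)CCC[C@H](O[Si](C)(C)C(C)(C)C)C[C@@H](O[Si](C)(C)C(C)(C)C)C[C@@H](O[Si](C)(C)C(C)(C)C)CCC[C@H](O[Si](C)(C)C(C)(C)C)CCC[C@@H](O[Si](C)(C)C(C)(C)C)CCC[C@H](O[Si](C)(C)C(C)(C)C)C=C | intermediate
49 | seco diene ester with free 33-OH (3R,5R,9S,13S,17R,21R,25S,27R,29S,33S,35R,36S) | CCCC[C@H](C)[C@H](OC(=O)C[C@H](C)C[C@H](O[Si](C)(C)C(C)(C)C)CCC[C@H](O[Si](C)(C)C(C)(C)C)CC=C)C[C@@H](O)CCC[C@H](O[Si](C)(C)C(C)(C)C)C[C@@H](O[Si](C)(C)C(C)(C)C)C[C@@H](O[Si](C)(C)C(C)(C)C)CCC[C@H](O[Si](C)(C)C(C)(C)C)CCC[C@@H](O[Si](C)(C)C(C)(C)C)CCC[C@H](O[Si](C)(C)C(C)(C)C)C=C | intermediate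
50 | nona-TBS diene ester (3R,5R,9S,13S,17R,21R,25S,27S,29S,33S,35R,36S) | CCCC[C@H](C)[C@H](OC(=O)C[C@H](C)C[C@H](O[Si](C)(C)C(C)(C)C)CCC[C@H](O[Si](C)(C)C(C)(C)C)CC=C)C[C@@H](O[Si](C)(C)C(C)(C)C)CCC[C@H](O[Si](C)(C)C(C)(C)C)C[C@@H](O[Si](C)(C)C(C)(C)C)C[C@@H](O[Si](C)(C)C(C)(C)C)CCC[C@H](O[Si](C)(C)C(C)(C)C)CCC[C@@H](O[Si](C)(C)C(C)(C)C)CCC[C@H](O[Si](C)(C)C(C)(C)C)C=C | intermediate
51 | nona-TBS 36-membered cycloalkene (C11=C12; E/Z mixture; other centres as 50) | CCCC[C@H](C)[C@H]1C[C@@H](O[Si](C)(C)C(C)(C)C)CCC[C@H](O[Si](C)(C)C(C)(C)C)C[C@@H](O[Si](C)(C)C(C)(C)C)C[C@@H](O[Si](C)(C)C(C)(C)C)CCC[C@H](O[Si](C)(C)C(C)(C)C)CCC[C@@H](O[Si](C)(C)C(C)(C)C)CCC[C@H](O[Si](C)(C)C(C)(C)C)C=CC[C@@H](O[Si](C)(C)C(C)(C)C)CCC[C@@H](O[Si](C)(C)C(C)(C)C)C[C@@H](C)CC(=O)O1 | intermediate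
52 | nona-TBS macrolactone (3R,5R,9R,13S,17S,21R,25S,27S,29S,33S,35R,36S) | CCCC[C@H](C)[C@H]1C[C@@H](O[Si](C)(C)C(C)(C)C)CCC[C@H](O[Si](C)(C)C(C)(C)C)C[C@@H](O[Si](C)(C)C(C)(C)C)C[C@@H](O[Si](C)(C)C(C)(C)C)CCC[C@H](O[Si](C)(C)C(C)(C)C)CCC[C@@H](O[Si](C)(C)C(C)(C)C)CCC[C@H](O[Si](C)(C)C(C)(C)C)CCC[C@@H](O[Si](C)(C)C(C)(C)C)CCC[C@@H](O[Si](C)(C)C(C)(C)C)C[C@@H](C)CC(=O)O1 | intermediate
53 | CNP0225459.2 (3R,5R,9R,13S,17S,21R,25S,27S,29S,33S,35R,36S) | CCCC[C@H](C)[C@H]1C[C@@H](O)CCC[C@H](O)C[C@@H](O)C[C@@H](O)CCC[C@H](O)CCC[C@@H](O)CCC[C@H](O)CCC[C@@H](O)CCC[C@@H](O)C[C@@H](C)CC(=O)O1 | target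

## Summary

Total step count: 34. Longest linear sequence: 21 steps (steps 14–34, from glutaryl dichloride 22).

Steps most likely to fail:

1. Step 33. Slow metathesis at the hindered vinyl group next to the C13 silyl ether could let acyclic metathesis of the allyl termini (dimer and oligomer formation) outrun ring closure, or the ruthenium hydride could isomerise or only partly hydrogenate the new alkene. The fallback replaces metathesis by a reductive carbonyl coupling and sets out from 50. Ozonolysis of both terminal alkenes (O3, CH2Cl2, −78 °C; PPh3) would give the C11,C12-dialdehyde F1. An intramolecular McMurry coupling (TiCl3(DME)1.5, Zn–Cu, DME, reflux, slow addition) would close the same C11=C12 bond to give cycloalkene 51. A separate hydrogenation (H2, Pd/C, EtOAc) would then rejoin the route at 52.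

2. Step 21. Silyl migration might occur too early or incompletely, so that the C27 carbanion is quenched or formed before 21 is consumed, and both epoxides of 32 might be opened. The fallback is a stepwise dithiane alkylation without the Brook relay and sets out from 21. 2-Lithio-1,3-dithiane (1,3-dithiane, n-BuLi, THF, −30 °C) would open 21 to give the hydroxy dithiane F2. Silylation (TBSCl, imidazole, DMF) would give its TBS ether F3. Deprotonation of F3 (t-BuLi, THF/HMPA, −78 °C) generates carbanion 36 directly, and addition to excess 32 comes back to the route at 37.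

3. Step 31. With only a small excess of the valuable aldehyde, hemiacetal formation and hydride transfer may stall while aldehyde self-condensation and 1,3-acyl migration compete. The fallback separates reduction from acylation and sets out from 48. An Evans–Tishchenko reaction with a large excess of benzaldehyde (SmI2 cat., THF, −10 °C) would give the C35 benzoate with free 33-OH, F4. TBSOTf/2,6-lutidine would give the 33-OTBS benzoate F5. DIBAL-H (CH2Cl2, −78 °C) would remove the benzoate to give the C35 alcohol F6. Separately, LiOH hydrolysis of ester 10 would give acid F7. Yamaguchi esterification of F6 with F7 (2,4,6-trichlorobenzoyl chloride, Et3N, then DMAP, toluene) comes back to the route at 50.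

## Further compounds

F1 | step 33 | C11,C12-dialdehyde from 50 (both CH=CH2 termini replaced by CH=O) | CCCC[C@H](C)[C@H](OC(=O)C[C@H](C)C[C@H](O[Si](C)(C)C(C)(C)C)CCC[C@H](O[Si](C)(C)C(C)(C)C)CC=O)C[C@@H](O[Si](C)(C)C(C)(C)C)CCC[C@H](O[Si](C)(C)C(C)(C)C)C[C@@H](O[Si](C)(C)C(C)(C)C)C[C@@H](O[Si](C)(C)C(C)(C)C)CCC[C@H](O[Si](C)(C)C(C)(C)C)CCC[C@@H](O[Si](C)(C)C(C)(C)C)CCC[C@H](O[Si](C)(C)C(C)(C)C)C=O
F2 | step 21 | (2S)-1-(1,3-dithian-2-yl)-6-[(4-methoxybenzyl)oxy]hexan-2-ol | COc1ccc(COCCCC[C@H](O)CC2SCCCS2)cc1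
F3 | step 21 | TBS ether of F2 | COc1ccc(COCCCC[C@H](O[Si](C)(C)C(C)(C)C)CC2SCCCS2)cc1
F4 | step 31 | C12–C40 C35 benzoate with free 33-OH (33S,35R,36S) | CCCC[C@H](C)[C@H](OC(=O)c1ccccc1)C[C@@H](O)CCC[C@H](O[Si](C)(C)C(C)(C)C)C[C@@H](O[Si](C)(C)C(C)(C)C)C[C@@H](O[Si](C)(C)C(C)(C)C)CCC[C@H](O[Si](C)(C)C(C)(C)C)CCC[C@@H](O[Si](C)(C)C(C)(C)C)CCC[C@H](O[Si](C)(C)C(C)(C)C)C=C
F5 | step 31 | C12–C40 C35 benzoate 33-OTBS ether | CCCC[C@H](C)[C@H](OC(=O)c1ccccc1)C[C@@H](O[Si](C)(C)C(C)(C)C)CCC[C@H](O[Si](C)(C)C(C)(C)C)C[C@@H](O[Si](C)(C)C(C)(C)C)C[C@@H](O[Si](C)(C)C(C)(C)C)CCC[C@H](O[Si](C)(C)C(C)(C)C)CCC[C@@H](O[Si](C)(C)C(C)(C)C)CCC[C@H](O[Si](C)(C)C(C)(C)C)C=C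
F6 | step 31 | C12–C40 C35 alcohol with 33-OTBS (hepta-TBS) | CCCC[C@H](C)[C@H](O)C[C@@H](O[Si](C)(C)C(C)(C)C)CCC[C@H](O[Si](C)(C)C(C)(C)C)C[C@@H](O[Si](C)(C)C(C)(C)C)C[C@@H](O[Si](C)(C)C(C)(C)C)CCC[C@H](O[Si](C)(C)C(C)(C)C)CCC[C@@H](O[Si](C)(C)C(C)(C)C)CCC[C@H](O[Si](C)(C)C(C)(C)C)C=C
F7 | step 31 | (3R,5R,9S)-5,9-bis(TBS-oxy)-3-methyldodec-11-enoic acid | OC(=O)C[C@H](C)C[C@H](O[Si](C)(C)C(C)(C)C)CCC[C@H](O[Si](C)(C)C(C)(C)C)CC=C
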